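Remark: the target has no stereocentre and no stereogenic double bond, so no configuration has to be set; the only stereogenic species on the route, the bridged lactone 15, is racemic and transient. 2,4-Dimethoxyphenol (6) and diketene (2) are taken as purchasable.

## Analysis of the target

Compound 19, methyl 2-[2-(hydroxymethyl)-4,6-dimethoxyphenoxy]-4-methyl-6-[(3-methylbut-2-en-1-yl)oxy]benzoate, is an achiral diaryl ether: two benzene rings joined through one oxygen. Every selectivity problem is therefore one of regiochemistry and chemoselectivity. Ring A is a benzoate whose ester carbon C1 lies between two different oxygens, the prenyl ether at C2 and the aryl ether at C6, with a methyl group at C4 and hydrogens at C3 and C5. Ring B carries the ether oxygen at C1', flanked by the hydroxymethyl group at C2' and a methoxy group at C6', with a second methoxy group at C4'. The sensitive functions are the aryl prenyl ether (acid, heat, hydrogenation), the electron-rich benzylic alcohol (ionisation, oxidation, attack on the ester across the ether bridge to an eight-membered lactone) and the methyl ester. The difficulty lies in the C6–O–C1' bond, which has three ortho substituents and is a poor candidate for late coupling of two finished arenes, and in telling apart the two oxygens that flank C1. The strategy rests on one mapping: C1, C2, C3 and C4 of ring A (ester, oxygen, hydrogen, methyl) are C3 to C6 of a 4-alkoxy-6-methyl-2-pyrone-3-carboxylate, and C5 and C6 can be the two carbons of an alkyne that already carries the ring B oxygen on the carbon that becomes C6. Ring A is thus assembled around the ether oxygen instead of being joined to it afterwards.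

## Retrosynthetic reasoning

**19 to 18.** The O–Si bond of the benzylic oxygen is cut last. Keeping the benzylic alcohol silylated until the end protects it from base, heat and hydrogenation and prevents lactonisation onto the ester. The forward step must remove silicon without generating a free alkoxide.

**18 to 17.** The O–CH2 bond of the prenyl ether is cut. The prenyl group is placed late because it would survive neither hydrogenolysis nor the thermal ring-forming step (Claisen rearrangement). The forward step is alkylation of the only phenol in 17.

**17 to 16.** The C2 oxygen is carried through ring formation as a benzyl ether. This group distinguishes the C2 oxygen from the C6 oxygen from the start, has no thermal rearrangement pathway, and is removed without acid or base.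

**16 to 5 and 14, through 15.** Ring A is cut at C4–C5 and C1–C6, with the O–C(=O) bridge of 15 restored in the backward sense. This is the place to cut because the aryl ether oxygen then sits on an sp carbon of 14 before ring A exists, so no hindered aryl C–O coupling is needed. The ester, the C2 oxygen, the methyl group and the aryloxy group all arrive in their final positions in one operation. The forward reaction must join the oxygen-bearing alkyne carbon to pyrone C3 and the CH terminus to pyrone C6, then expel the bridge from 15.

**14 to 11, through 13 and 12; 11 to 9 and 10.** The two alkyne carbons come from 10. The O–C(sp2) bond of 11 is formed by adding the phenoxide of 9 to the chloroalkyne that 10 gives with base. Elimination to 12, chlorine–lithium exchange to 13 and protonation then give 14. This uses the phenol oxygen of ring B directly as the nucleophile, and the hindrance around it matters little for so slim an electrophile.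

**9 to 8, 7 and 6.** The C2'–CH2 bond is cut back to 6, which has only one free position ortho to the hydroxyl. Ortho-formylation gives 7, reduction gives 8, and selective silylation of the primary alcohol gives 9.

**5 to 4; 4 to 1 and 2, through 3.** The benzyl ether of 5 comes from O-alkylation of the vinylogous acid 4. The pyrone ring of 4 is cut at the C3–C4 bond and the O1–C2 lactone bond: C-acylation of 1 by 2 gives 3, which lactonises. All six ring atoms of the diene and the ester carbon thus come from two bulk chemicals in one step.

## Alternatives that were turned down

**Alternative 1:** Ring B grown on a finished ring A.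
- Disconnection: ring B is cut at C1'–C2' and C4'–C5'.
- Forward key step: an alkoxide base forms the enolate of the ring A aryloxyacetone A1 at the carbon bearing the aryloxy group. This adds to the silyloxy crotonate A2 (Michael addition, C1'–C2'). The enolate on the methyl side of the ketone then attacks the ester (Claisen closure, C4'–C5') to give the cyclohexane-1,3-dione A3, racemic, whose two centres disappear on aromatisation.
- For it: the hindered ether oxygen is attached to ring A by a plain O-alkylation before ring B exists. The annulation is classical ionic chemistry at ambient temperature with cheap reagents. In mildness and depth of precedent it is stronger than the thermal cycloaddition chosen here.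
- Against it: A3 has ring B at the wrong oxidation level, so a dehydrogenation to the resorcinol and a double O-methylation must follow. These must leave untouched the free salicylate hydroxyl of ring A that is to take the prenyl group. A1 has two enolisable positions, and the annulation needs the more hindered one as Michael donor. The base can also direct the methyl-side enolate onto the ring A ester.
- Comparison: four to five steps would follow the key step instead of three. The chosen route brings ring B in already aromatic and fully methylated, so nothing after the key step changes its oxidation level.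

**Alternative 2:** Aryne three-component coupling.
- Disconnection: the O–C6 bond and the C1–carboxyl bond of ring A, both at once.
- Forward key step: fluoride releases the aryne from the ortho-silyl aryl triflate A4. The caesium phenoxide of the ring B phenol A5 adds at the aryne carbon remote from the acetal oxygen (C6). The aryl anion left at C1 is carboxylated in the same flask to give the acid A6.
- For it: two complete arenes and the carboxyl carbon are joined in one operation at room temperature. Arynes accept hindered phenoxides, and the 3-alkoxy group of the aryne fixes the position of attack. In convergence and mildness this is as strong as the chosen key step, or stronger.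
- Against it: A4, with its 1,2,3,5-pattern, needs a regiocontrolled multistep synthesis. The phenoxide is reversibly carbonated by the gas that has to trap the anion. The aryl anion may be protonated before it is carboxylated, which would give the ether without the C1 carboxyl. After the key step an esterification, acid removal of two acetal groups next to an electron-rich benzylic oxygen, and a selective prenylation are still needed.
- Comparison: the chosen route carries the ester carbon from the start as part of 5, avoids a three-way competition of nucleophile, aryne and electrophile, and reaches both precursors in seven simple steps.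

**Alternative 3:** Normal-demand Diels–Alder on an aryloxypropiolate.
- Disconnection: ring A is cut at C5–C6 and C1–C2, with the ester and the aryloxy group both on the alkyne.
- Forward key step: the aryloxypropiolate A7 reacts with the bis-silyl ketene acetal diene A8. Loss of silanol from the adduct gives the free salicylate A9, which is the same compound as 17.
- For it: the salicylate hydroxyl emerges unprotected, so the benzylation and the hydrogenolysis of the chosen route are saved. A7 is available from the same acetylide 13. In step count this alternative is the stronger one.
- Against it: A7 is a push–pull alkyne whose aryloxy donor lowers its reactivity as a dienophile. A8 necessarily has a cis substituent at its oxygenated terminus and is a strong carbon nucleophile. Conjugate addition at the aryloxy-bearing carbon with expulsion of the ring B phenoxide therefore competes with cycloaddition and would sever the two rings. A8 is also moisture-sensitive.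
- Comparison: in the chosen key step the aryloxy group never sits β to an acceptor in an anionic intermediate that could expel it. Regiochemistry is enforced jointly by the ester, the lactone and the 4-alkoxy group. The alternative is kept as the reserve for step 8 because it rejoins the route at 17.

Key step: step 8

## Route

Step 1
Reactants: 1 dimethyl malonate; 2 diketene
Product: 4 methyl 4-hydroxy-6-methyl-2-oxo-2H-pyran-3-carboxylate, via dimethyl 2-(3-oxobutanoyl)propanedioate 3 (not isolated)
Conditions: NaH, THF, 0 °C; then 2, 0 °C → rt; 1 M HCl
Reagents that add atoms: none
Why: Ring-opening C-acylation of sodiomalonate by diketene gives the acetoacetylmalonate 3 as its enolate; the enol oxygen of the terminal methyl ketone then attacks one malonate ester (six-membered lactonisation with loss of methanol), a known route to 3-alkoxycarbonyl-4-hydroxy-6-methyl-2-pyrones.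

Step 2
Reactants: 4 methyl 4-hydroxy-6-methyl-2-oxo-2H-pyran-3-carboxylate
Product: 5 methyl 4-(benzyloxy)-6-methyl-2-oxo-2H-pyran-3-carboxylate
Conditions: BnOH, PPh3, DIAD, THF, 0 °C → rt
Reagents that add atoms: benzyl alcohol, OCc1ccccc1
Why: Mitsunobu O-alkylation; the vinylogous acid 4 is acidic enough to protonate the betaine and its 4-oxygen attacks the benzyloxyphosphonium ion; C3 is fully substituted, so C-alkylation is blocked, and alkylation at the 4-oxygen, the usual outcome for 4-hydroxy-2-pyrones, keeps the 2-pyrone intact.

Step 3
Reactants: 6 2,4-dimethoxyphenol
Product: 7 2-hydroxy-3,5-dimethoxybenzaldehyde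
Conditions: MgCl2, Et3N, (CH2O)n, MeCN, reflux; then 1 M HCl
Reagents that add atoms: formaldehyde (from paraformaldehyde), C=O
Why: Magnesium-mediated ortho-formylation (Casnati–Skattebøl reaction); the magnesium phenoxide delivers coordinated formaldehyde to the only free ortho position, and the resulting benzylic alkoxide is oxidised to the aldehyde by hydride transfer to a second formaldehyde.

Step 4
Reactants: 7 2-hydroxy-3,5-dimethoxybenzaldehyde
Product: 8 2-(hydroxymethyl)-4,6-dimethoxyphenol
Conditions: NaBH4, MeOH, 0 °C; aq. NH4Cl
Reagents that add atoms: none
Why: Hydride reduction of the aryl aldehyde; nothing else in 7 is reducible by NaBH4, and the mild ammonium chloride work-up avoids acid-induced ionisation of the electron-rich salicyl alcohol.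

Step 5
Reactants: 8 2-(hydroxymethyl)-4,6-dimethoxyphenol
Product: 9 2-[(tert-butyldimethylsilyloxy)methyl]-4,6-dimethoxyphenol
Conditions: TBSCl (1.05 equiv), imidazole, CH2Cl2, 0 °C
Reagents that add atoms: tert-butyldimethylsilyl chloride (TBSCl), CC(C)(C)[Si](C)(C)Cl
Why: Chemoselective silylation; the primary benzylic alcohol reacts with the silylimidazolium species faster than the neutral, doubly ortho-substituted and hydrogen-bonded phenol, and silicon on the alkyl oxygen is also the thermodynamically preferred position because phenoxide is the better leaving group.

Step 6
Reactants: 9 2-[(tert-butyldimethylsilyloxy)methyl]-4,6-dimethoxyphenol; 10 trichloroethylene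
Product: 11 tert-butyl[(2-{[(E)-1,2-dichloroethenyl]oxy}-3,5-dimethoxyphenyl)methoxy]dimethylsilane
Conditions: K2CO3, DMF, 70 °C
Reagents that add atoms: none
Why: Base converts 10 into dichloroacetylene in the flask and the phenoxide of 9 adds to it; anti protonation of the vinyl anion gives the (E)-1,2-dichlorovinyl ether, a known preparation of such ethers from phenols; the haloalkyne is never isolated and the silyl ether is stable to anhydrous carbonate.

Step 7
Reactants: 11 tert-butyl[(2-{[(E)-1,2-dichloroethenyl]oxy}-3,5-dimethoxyphenyl)methoxy]dimethylsilane
Product: 14 tert-butyl[(2-ethynyloxy-3,5-dimethoxyphenyl)methoxy]dimethylsilane, via chloroethynyl aryl ether 12 (not isolated), via lithium aryloxyacetylide 13 (not isolated)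
Conditions: n-BuLi (2.3 equiv), THF, −78 → −40 °C; then H2O, −78 °C → rt
Reagents that add atoms: none
Why: The first equivalent of n-BuLi removes the vinylic hydrogen and the carbenoid eliminates LiCl to give 12; chlorine–lithium exchange with the second equivalent gives 13, which water protonates to the terminal ynol ether 14 (the established dichlorovinyl ether route to aryl ynol ethers); the low temperature suppresses ring and benzylic lithiation and leaves the silyl ether intact.

Step 8
Reactants: 5 methyl 4-(benzyloxy)-6-methyl-2-oxo-2H-pyran-3-carboxylate; 14 tert-butyl[(2-ethynyloxy-3,5-dimethoxyphenyl)methoxy]dimethylsilane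
Product: 16 methyl 2-(benzyloxy)-6-{2-[(tert-butyldimethylsilyloxy)methyl]-4,6-dimethoxyphenoxy}-4-methylbenzoate, via bridged bicyclic lactone 15 (not isolated)
Conditions: 5 (1.5 equiv), BHT (cat.), PhMe (1 M), 120 °C, sealed tube
Reagents that add atoms: none
Why: The pyrone 5 is the electron-poor 4π component (its LUMO is lowered by the lactone carbonyl and the C3 ester) and the ynol ether 14 is the electron-rich 2π component, so an inverse-electron-demand [4+2] cycloaddition across pyrone C3 and C6 is expected on heating. The bond from the nucleophilic CH terminus of 14 to the electrophilic pyrone C6 should run ahead of the bond from the oxygen-bearing alkyne carbon to C3, where the developing negative charge is held by both carbonyl groups and the positive charge by the aryloxy oxygen. This closes ring A as the 2-oxabicyclo[2.2.2]octadienone 15 (intermolecular [4+2] closure forming C4–C5 and C1–C6 of ring A), which at the reaction temperature loses its O–C(=O) bridge as CO2 by retro-[4+2] and gives the benzoate 16 irreversibly. The closest known reaction type is the cycloaddition–decarboxylation of 3-alkoxycarbonyl-2-pyrones with ketene acetals, ynamines and alkoxyalkynes, and more generally of 2-pyrones with alkynes, to give benzoates. No stereocentre is present in 16; the two bridgehead centres of racemic 15 are destroyed in the extrusion. The selectivity required is regiochemical (aryloxy ortho, not meta, to the ester) and is secured by the matched polarisation just described, which the 4-benzyloxy donor reinforces by raising electron density at C3 while leaving C6 as the acceptor terminus. Because an alkyne is used, the arene forms without an elimination step, so the aryloxy group cannot be expelled; 14 has no β-hydrogen for ketene-forming retro-ene cleavage, and the excess of the cheap diene, the high concentration, the radical inhibitor and the acid-free medium favour capture of 14 over its oligomerisation or hydration.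

Step 9
Reactants: 16 methyl 2-(benzyloxy)-6-{2-[(tert-butyldimethylsilyloxy)methyl]-4,6-dimethoxyphenoxy}-4-methylbenzoate
Product: 17 methyl 2-{2-[(tert-butyldimethylsilyloxy)methyl]-4,6-dimethoxyphenoxy}-6-hydroxy-4-methylbenzoate
Conditions: H2 (1 atm), 10% Pd/C, EtOAc, rt
Reagents that add atoms: none
Why: Hydrogenolysis of the aryl benzyl ether; in neutral EtOAc, with the reaction stopped once 16 is consumed, the diaryl ether, the ester and the slower-reacting silylated benzylic C–O bond of ring B should remain, and no alkene is present at this stage.

Step 10
Reactants: 17 methyl 2-{2-[(tert-butyldimethylsilyloxy)methyl]-4,6-dimethoxyphenoxy}-6-hydroxy-4-methylbenzoate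
Product: 18 methyl 2-{2-[(tert-butyldimethylsilyloxy)methyl]-4,6-dimethoxyphenoxy}-4-methyl-6-[(3-methylbut-2-en-1-yl)oxy]benzoate
Conditions: prenyl bromide, K2CO3, DMF, rt
Reagents that add atoms: prenyl bromide (1-bromo-3-methylbut-2-ene), CC(C)=CCBr
Why: Williamson ether synthesis; the only acidic hydroxyl is the salicylate phenol, and its phenoxide displaces bromide at the primary allylic carbon (SN2) at a temperature far below that of any Claisen rearrangement.

Step 11
Reactants: 18 methyl 2-{2-[(tert-butyldimethylsilyloxy)methyl]-4,6-dimethoxyphenoxy}-4-methyl-6-[(3-methylbut-2-en-1-yl)oxy]benzoate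
Product: 19 methyl 2-[2-(hydroxymethyl)-4,6-dimethoxyphenoxy]-4-methyl-6-[(3-methylbut-2-en-1-yl)oxy]benzoate
Conditions: Bu4NF, AcOH (1:1), THF, 0 °C → rt
Reagents that add atoms: none
Why: Fluoride-induced cleavage of the Si–O bond; acetic acid buffering keeps the liberated benzylic oxygen protonated so that it cannot attack the methyl ester across the diaryl ether (eight-membered lactonisation), and the prenyl ether and the ester are inert to these conditions.

## Compound list

1 | dimethyl malonate (dimethyl propanedioate) | COC(=O)CC(=O)OC | starting material
2 | diketene (4-methylideneoxetan-2-one) | C=C1CC(=O)O1 | starting material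
3 | dimethyl 2-(3-oxobutanoyl)propanedioate (formed as its sodium enolate) | COC(=O)C(C(=O)OC)C(=O)CC(C)=O | intermediate (not isolated)
4 | methyl 4-hydroxy-6-methyl-2-oxo-2H-pyran-3-carboxylate | COC(=O)c1c(O)cc(C)oc1=O | intermediate
5 | methyl 4-(benzyloxy)-6-methyl-2-oxo-2H-pyran-3-carboxylate | COC(=O)c1c(OCc2ccccc2)cc(C)oc1=O | intermediate
6 | 2,4-dimethoxyphenol | COc1ccc(O)c(OC)c1 | starting material
7 | 2-hydroxy-3,5-dimethoxybenzaldehyde | COc1cc(C=O)c(O)c(OC)c1 | intermediate
8 | 2-(hydroxymethyl)-4,6-dimethoxyphenol | COc1cc(CO)c(O)c(OC)c1 | intermediate
9 | 2-[(tert-butyldimethylsilyloxy)methyl]-4,6-dimethoxyphenol | COc1cc(CO[Si](C)(C)C(C)(C)C)c(O)c(OC)c1 | intermediate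
10 | trichloroethylene (1,1,2-trichloroethene) | ClC=C(Cl)Cl | starting material
11 | tert-butyl[(2-{[(E)-1,2-dichloroethenyl]oxy}-3,5-dimethoxyphenyl)methoxy]dimethylsilane | Cl/C=C(/Cl)Oc1c(CO[Si](C)(C)C(C)(C)C)cc(OC)cc1OC | intermediate
12 | tert-butyl({2-[(chloroethynyl)oxy]-3,5-dimethoxyphenyl}methoxy)dimethylsilane | ClC#COc1c(CO[Si](C)(C)C(C)(C)C)cc(OC)cc1OC | intermediate (not isolated)
13 | lithium 2-{2-[(tert-butyldimethylsilyloxy)methyl]-4,6-dimethoxyphenoxy}ethynide | [Li]C#COc1c(CO[Si](C)(C)C(C)(C)C)cc(OC)cc1OC | intermediate (not isolated)
14 | tert-butyl[(2-ethynyloxy-3,5-dimethoxyphenyl)methoxy]dimethylsilane | C#COc1c(CO[Si](C)(C)C(C)(C)C)cc(OC)cc1OC | intermediate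
15 | methyl 5-(benzyloxy)-8-{2-[(tert-butyldimethylsilyloxy)methyl]-4,6-dimethoxyphenoxy}-1-methyl-3-oxo-2-oxabicyclo[2.2.2]octa-5,7-diene-4-carboxylate (racemic, one enantiomer drawn) | COC(=O)[C@@]12C(=O)O[C@@](C)(C=C1OCc1ccccc1)C=C2Oc1c(CO[Si](C)(C)C(C)(C)C)cc(OC)cc1OC | intermediate (not isolated)
16 | methyl 2-(benzyloxy)-6-{2-[(tert-butyldimethylsilyloxy)methyl]-4,6-dimethoxyphenoxy}-4-methylbenzoate | COC(=O)c1c(OCc2ccccc2)cc(C)cc1Oc1c(CO[Si](C)(C)C(C)(C)C)cc(OC)cc1OC | intermediate
17 | methyl 2-{2-[(tert-butyldimethylsilyloxy)methyl]-4,6-dimethoxyphenoxy}-6-hydroxy-4-methylbenzoate | COC(=O)c1c(O)cc(C)cc1Oc1c(CO[Si](C)(C)C(C)(C)C)cc(OC)cc1OC | intermediate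
18 | methyl 2-{2-[(tert-butyldimethylsilyloxy)methyl]-4,6-dimethoxyphenoxy}-4-methyl-6-[(3-methylbut-2-en-1-yl)oxy]benzoate | COC(=O)c1c(OCC=C(C)C)cc(C)cc1Oc1c(CO[Si](C)(C)C(C)(C)C)cc(OC)cc1OC | intermediate
19 | methyl 2-[2-(hydroxymethyl)-4,6-dimethoxyphenoxy]-4-methyl-6-[(3-methylbut-2-en-1-yl)oxy]benzoate | COC(=O)c1c(OCC=C(C)C)cc(C)cc1Oc1c(CO)cc(OC)cc1OC | target

## Step count and least certain steps

Total step count: 11. Longest linear sequence: 9 steps (6 to 19, steps 3 to 11); the pyrone 5 is made in 2 steps and joins at step 8.

**Step 8 (key step).** The most likely failure is that hydration, oligomerisation or other thermal consumption of the ynol ether outruns the cycloaddition, because the 4-benzyloxy donor raises the LUMO of the diene and the 6-methyl group hinders the first bond formation at C6. A stepwise addition that stops short of ring closure is a second possibility. High pressure at room temperature would be tried first. The fallback reverses the electron demand and sets out from 11. Treatment with n-BuLi and then methyl chloroformate traps the acetylide 13 as methyl 3-{2-[(tert-butyldimethylsilyloxy)methyl]-4,6-dimethoxyphenoxy}prop-2-ynoate F1. Heating F1 in PhMe with 3-methyl-1,1-bis(trimethylsilyloxy)buta-1,3-diene F2, then mild acid work-up, should give the salicylate by normal-demand Diels–Alder reaction and loss of silanol. F2 would be made from commercial 3-methylbut-2-enoic acid by double deprotonation–silylation with LiN(i-Pr)2 and Me3SiCl. The route is rejoined at 17, and steps 8 and 9 are bypassed.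

**Step 7.** The most likely failure is loss of the terminal ynol ether during isolation, through hydration on silica or oligomerisation on concentration. Ring or benzylic lithiation by excess n-BuLi is a second possibility. The fallback sets out from 11 and quenches the acetylide 13 with Me3SiCl instead of water. This gives tert-butyl[(3,5-dimethoxy-2-{[(trimethylsilyl)ethynyl]oxy}phenyl)methoxy]dimethylsilane F3, a capped ynol ether that can be purified and stored. The C–Si bond is cleaved with catalytic K2CO3 in MeOH at 0 °C immediately before the cycloaddition. The route is rejoined at 14.

**Step 2.** The most likely failure is alkylation of the ambident pyronate at the lactone carbonyl oxygen instead of the 4-oxygen, or sluggish reaction of the strongly stabilised anion. The fallback inverts the polarity and sets out from 4. TsCl and Et3N in CH2Cl2 give methyl 6-methyl-4-[(4-methylbenzenesulfonyl)oxy]-2-oxo-2H-pyran-3-carboxylate F4. Benzyl alcohol and K2CO3 in MeCN then replace the sulfonate by addition–elimination at C4, which can only place the benzyloxy group on that carbon. The route is rejoined at 5.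

**Step 5.** The most likely failure is competing silylation of the phenol oxygen or double silylation, which would leave no free phenol for step 6. The fallback sets out from 8 and silylates exhaustively (excess TBSCl, imidazole, DMF) to tert-butyl({2-[(tert-butyldimethylsilyl)oxy]-3,5-dimethoxyphenyl}methoxy)dimethylsilane F5. The aryl silyl ether alone is then cleaved with K2CO3 in MeOH, since phenoxide is the better leaving group. The route is rejoined at 9.

## Further compounds

F1 | step 8 | methyl 3-{2-[(tert-butyldimethylsilyloxy)methyl]-4,6-dimethoxyphenoxy}prop-2-ynoate | COC(=O)C#COc1c(CO[Si](C)(C)C(C)(C)C)cc(OC)cc1OC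
F2 | step 8 | 3-methyl-1,1-bis(trimethylsilyloxy)buta-1,3-diene | C=C(C)C=C(O[Si](C)(C)C)O[Si](C)(C)C
F3 | step 7 | tert-butyl[(3,5-dimethoxy-2-{[(trimethylsilyl)ethynyl]oxy}phenyl)methoxy]dimethylsilane | C[Si](C)(C)C#COc1c(CO[Si](C)(C)C(C)(C)C)cc(OC)cc1OC
F4 | step 2 | methyl 6-methyl-4-[(4-methylbenzenesulfonyl)oxy]-2-oxo-2H-pyran-3-carboxylate | COC(=O)c1c(OS(=O)(=O)c2ccc(C)cc2)cc(C)oc1=O
F5 | step 5 | tert-butyl({2-[(tert-butyldimethylsilyl)oxy]-3,5-dimethoxyphenyl}methoxy)dimethylsilane | COc1cc(CO[Si](C)(C)C(C)(C)C)c(O[Si](C)(C)C(C)(C)C)c(OC)c1
A1 | alternative 1 | methyl 2-hydroxy-4-methyl-6-(2-oxopropoxy)benzoate | COC(=O)c1c(O)cc(C)cc1OCC(C)=O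
A2 | alternative 1 | methyl (2E)-4-[(tert-butyldimethylsilyl)oxy]but-2-enoate | COC(=O)/C=C/CO[Si](C)(C)C(C)(C)C
A3 | alternative 1 | methyl 2-{[2-(tert-butyldimethylsilyloxymethyl)-4,6-dioxocyclohexyl]oxy}-6-hydroxy-4-methylbenzoate (racemic, one diastereomer drawn) | CC(C)(C)[Si](C)(C)OC[C@@H]1CC(=O)CC(=O)[C@H]1Oc1cc(C)cc(O)c1C(=O)OC
A4 | alternative 2 | 3-(methoxymethoxy)-5-methyl-2-(trimethylsilyl)phenyl trifluoromethanesulfonate | COCOc1cc(C)cc(OS(=O)(=O)C(F)(F)F)c1[Si](C)(C)C
A5 | alternative 2 | 2,4-dimethoxy-6-[(methoxymethoxy)methyl]phenol | COCOCc1cc(OC)cc(OC)c1O
A6 | alternative 2 | 2-{2,4-dimethoxy-6-[(methoxymethoxy)methyl]phenoxy}-6-(methoxymethoxy)-4-methylbenzoic acid | OC(=O)c1c(OCOC)cc(C)cc1Oc1c(COCOC)cc(OC)cc1OC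
A7 | alternative 3 | methyl 3-{2-[(tert-butyldimethylsilyloxy)methyl]-4,6-dimethoxyphenoxy}prop-2-ynoate | COC(=O)C#COc1c(CO[Si](C)(C)C(C)(C)C)cc(OC)cc1OC
A8 | alternative 3 | 3-methyl-1,1-bis(trimethylsilyloxy)buta-1,3-diene | C=C(C)C=C(O[Si](C)(C)C)O[Si](C)(C)C
A9 | alternative 3 | methyl 2-[2-(tert-butyldimethylsilyloxymethyl)-4,6-dimethoxyphenoxy]-6-hydroxy-4-methylbenzoate | COC(=O)c1c(O)cc(C)cc1Oc1c(CO[Si](C)(C)C(C)(C)C)cc(OC)cc1OC
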